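**Plan**
- Feature: in ring C, C2 is a single sp2 carbon bonded only to O1, C3 and C1' of the 2',6'-dioxygenated ring B, so in retrosynthesis it is carbon monoxide.
- Cuts: the masking groups go first (5-O-methyl, 6-O-MOM, 2'-O-MOM). Then C1'–C2, C2–C3 and C2–O1 are cut together, leaving a ring-B aryl iodide, CO and a ring-A 2-hydroxyacetophenone.
- Ring A is bought as 1,2,3,5-tetramethoxybenzene. It is acetylated with loss of the crowded ortho methyl group, Elbs oxidation installs the future O6, and that oxygen is MOM-protected. The only methyl ether to be removed at the end is then the carbonyl-chelated one at C5.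
- Ring B is bought as 3-methoxyphenol, which is converted to its MOM ether, lithiated between the two oxygens and iodinated.
- Forward order: rings A and B come ready-made, and ring C is the only ring formed, closing in the three-component carbonylation. One boron trichloride treatment then frees the three hydroxyl groups.
- Stereochemistry: there is none to set, because the target has no stereocentre and no hindered axis.

Key step: step 6

Assumption: the C2–C1' axis is flanked on the chromone side only by O1 and C3–H and rotates freely, so the target is achiral and no enantiocontrol is called for.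
Assumption: 1,2,3,5-tetramethoxybenzene, 3-methoxyphenol and carbon monoxide are taken as catalogue items.
Numbering: acetophenone numbering is used for 2–6 and flavone numbering for the atoms of 12–16.

**Step 1**
Reactants: 1 1,2,3,5-tetramethoxybenzene
Product: 3 2-hydroxy-3,4,6-trimethoxyacetophenone, via 2,3,4,6-tetramethoxyacetophenone 2 (not isolated)
Conditions: AcCl (1.1 equiv), AlCl3 (2.5 equiv), Et2O, 0 °C → rt; then ice-water
Reagents that add atoms: acetyl chloride, CC(=O)Cl
Why: Friedel–Crafts acylation at one of the two equivalent free positions is followed in the same pot by aluminium-chelate-assisted cleavage of an ortho methyl ether, and the 2-methoxy group is the one lost because it is wedged between the acetyl and 3-methoxy groups and twisted out of conjugation, a long-established outcome for this arene.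

**Step 2**
Reactants: 3 2-hydroxy-3,4,6-trimethoxyacetophenone
Product: 5 2,5-dihydroxy-3,4,6-trimethoxyacetophenone, via potassium aryl sulfate 4 (not isolated)
Conditions: K2S2O8, aq KOH, 10–20 °C; acidify and extract unchanged 3; then conc. HCl, 85–90 °C, N2
Reagents that add atoms: potassium peroxodisulfate, [K+].[K+].[O-]S(=O)(=O)OOS(=O)(=O)[O-]
Why: In the Elbs persulfate oxidation the phenoxide of 3 attacks the peroxide oxygen through its para carbon C5, the only unsubstituted ring position, and acid hydrolysis of sulfate ester 4 frees the hydroquinone, with unreacted 3 recoverable before the hydrolysis.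

**Step 3**
Reactants: 5 2,5-dihydroxy-3,4,6-trimethoxyacetophenone
Product: 6 2-hydroxy-3,4,6-trimethoxy-5-(methoxymethoxy)acetophenone
Conditions: MOMCl (1.05 equiv), iPr2NEt, CH2Cl2, 0 °C, N2
Reagents that add atoms: chloromethyl methyl ether, COCCl
Why: O-alkylation with an α-chloro ether under a mild amine base distinguishes the two phenols because the 2-OH is held in a hydrogen bond to the acetyl carbonyl, which is the standard basis for selective protection of polyhydroxyacetophenones.

**Step 4**
Reactants: 7 3-methoxyphenol
Product: 8 1-methoxy-3-(methoxymethoxy)benzene
Conditions: MOMCl, iPr2NEt, CH2Cl2, 0 °C → rt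
Reagents that add atoms: chloromethyl methyl ether, COCCl
Why: This is a routine phenol O-alkylation, and MOM is chosen because it is a strong ortho-director for step 5 and inert to the amidine base of step 6.

**Step 5**
Reactants: 8 1-methoxy-3-(methoxymethoxy)benzene
Product: 10 2-iodo-1-methoxy-3-(methoxymethoxy)benzene, via 2-lithio arene 9 (not isolated)
Conditions: n-BuLi, THF, 0 °C; then I2, −78 °C → rt
Reagents that add atoms: iodine, II; n-butyllithium, [Li]CCCC (lithium of 9 only)
Why: In this directed ortho-metalation C2 lies between two coordinating oxygens whose cooperative effect makes it the kinetically most acidic site, and the iodine quench places the halogen where electrophilic iodination would not go.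

**Step 6**
Reactants: 6 2-hydroxy-3,4,6-trimethoxy-5-(methoxymethoxy)acetophenone; 10 2-iodo-1-methoxy-3-(methoxymethoxy)benzene (1.3 equiv); 11 carbon monoxide
Product: 14 5,7,8,6'-tetramethoxy-6,2'-bis(methoxymethoxy)flavone, via aryl ester 12 (not isolated), via 1,3-diketone 13 (not isolated)
Conditions: Pd(OAc)2 (5 mol %), Xantphos (6 mol %), DBU (4 equiv), CO (5 bar), DMSO, 80 °C, then 120 °C
Reagents that add atoms: carbon monoxide (11), [C-]#[O+]
Why: Pd(0) adds into the C1'–I bond of 10, CO inserts (a step the two ortho oxygens favour, because it moves palladium one atom away from the crowded ring), and the DBU-generated phenoxide of 6 takes the aroyl group from palladium to give ester 12, which fixes C1'–C2. DBU then enolises the acetyl group and a Baker–Venkataraman O-to-C acyl shift gives diketone 13 (C2–C3); if the enolate of 6 captured the aroylpalladium directly the same diketone would result, so both acyl-transfer paths converge. Ring C, the only ring made in the route, closes by 6-exo-trig addition of the ring-A phenoxide to the C2 carbonyl and E1cB loss of water across C2–C3 (C2–O1). The closest known reaction type is the palladium-catalysed carbonylative coupling of aryl halides with 2-hydroxyacetophenones to flavones under an amidine base, of which this is a sterically demanding member; for that reason the iodide, a wide-bite-angle diphosphine that speeds acyl–oxygen reductive elimination, an excess of 10 and a two-temperature programme are chosen. No stereocentre is formed. The step needs closure through the ring-A oxygen only and carbonylative rather than direct coupling: the first is secured because 6 carries a single free phenol while O6 and O2' are base-stable MOM ethers, and the second by the CO pressure and by the fact that a di-ortho-substituted arylpalladium has no faster outlet than CO insertion.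

**Step 7**
Reactants: 14 5,7,8,6'-tetramethoxy-6,2'-bis(methoxymethoxy)flavone
Product: 16 5,6,2'-trihydroxy-7,8,6'-trimethoxyflavone, via 6,2'-dihydroxy-5,7,8,6'-tetramethoxyflavone 15 (not isolated)
Conditions: BCl3 (5 equiv), CH2Cl2, −78 → 0 °C; then 1 M HCl, THF, rt
Reagents that add atoms: none
Why: Boron trichloride cleaves the two aryl MOM acetals at low temperature and, on warming, the one methyl ether whose oxygen shares boron with the C4 carbonyl in a six-membered chelate (the standard peri-selective demethylation of 5-methoxyflavones), while the 7-, 8- and 6'-methyl ethers lack such assistance and should stay.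

**Compound list**
1 | 1,2,3,5-tetramethoxybenzene | COc1cc(OC)c(OC)c(OC)c1 | starting material
2 | 2,3,4,6-tetramethoxyacetophenone | CC(=O)c1c(OC)cc(OC)c(OC)c1OC | intermediate (not isolated)
3 | 2-hydroxy-3,4,6-trimethoxyacetophenone | CC(=O)c1c(OC)cc(OC)c(OC)c1O | intermediate
4 | potassium 3-acetyl-4-hydroxy-2,5,6-trimethoxyphenyl sulfate | CC(=O)c1c(OC)c(OS(=O)(=O)[O-])c(OC)c(OC)c1O.[K+] | intermediate (not isolated)
5 | 2,5-dihydroxy-3,4,6-trimethoxyacetophenone | CC(=O)c1c(OC)c(O)c(OC)c(OC)c1O | intermediate
6 | 2-hydroxy-3,4,6-trimethoxy-5-(methoxymethoxy)acetophenone | CC(=O)c1c(OC)c(OCOC)c(OC)c(OC)c1O | intermediate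
7 | 3-methoxyphenol | COc1cccc(O)c1 | starting material
8 | 1-methoxy-3-(methoxymethoxy)benzene | COCOc1cccc(OC)c1 | intermediate
9 | 2-lithio-1-methoxy-3-(methoxymethoxy)benzene | [Li]c1c(OC)cccc1OCOC | intermediate (not isolated)
10 | 2-iodo-1-methoxy-3-(methoxymethoxy)benzene | COCOc1cccc(OC)c1I | intermediate
11 | carbon monoxide | [C-]#[O+] | starting material
12 | 2-acetyl-3,5,6-trimethoxy-4-(methoxymethoxy)phenyl 2-methoxy-6-(methoxymethoxy)benzoate | CC(=O)c1c(OC)c(OCOC)c(OC)c(OC)c1OC(=O)c1c(OC)cccc1OCOC | intermediate (not isolated)
13 | 1-[2-hydroxy-3,4,6-trimethoxy-5-(methoxymethoxy)phenyl]-3-[2-methoxy-6-(methoxymethoxy)phenyl]propane-1,3-dione | COCOc1cccc(OC)c1C(=O)CC(=O)c1c(O)c(OC)c(OC)c(OCOC)c1OC | intermediate (not isolated)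
14 | 5,7,8,6'-tetramethoxy-6,2'-bis(methoxymethoxy)flavone | COCOc1cccc(OC)c1-c1cc(=O)c2c(OC)c(OCOC)c(OC)c(OC)c2o1 | intermediate
15 | 6,2'-dihydroxy-5,7,8,6'-tetramethoxyflavone (held in the flask as its boron aryloxides) | COc1cccc(O)c1-c1cc(=O)c2c(OC)c(O)c(OC)c(OC)c2o1 | intermediate (not isolated)
16 | 5,6,2'-trihydroxy-7,8,6'-trimethoxyflavone (achiral) | COc1cccc(O)c1-c1cc(=O)c2c(O)c(O)c(OC)c(OC)c2o1 | target

Total step count: 7
Longest linear sequence: 5 steps (1, 2, 3, 6, 7)

**Steps most likely to fail**

Step 6. Transfer of the crowded aroyl group from palladium to an equally crowded phenoxide may be slower than hydrolysis of the acylpalladium or reduction of the iodide. The cascade may also stall before the dehydration. The fallback sets out from 8 and 6 and comes back at 14, and it brings C2 in at the aldehyde oxidation level.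
- Lithio arene 9, made from 8 as in step 5, is quenched with DMF to give 2-methoxy-6-(methoxymethoxy)benzaldehyde F1.
- Claisen–Schmidt condensation of this aldehyde with 6 (KOH, EtOH, rt) gives the (E)-2'-hydroxychalcone F2. The electrophilic carbon here is far less shielded than an aroyl carbon.
- Sodium acetate in refluxing ethanol closes the chalcone by oxa-Michael addition to the racemic flavanone F3.
- Iodine in hot pyridine, the standard basic dehydrogenation of flavanones, spares both MOM acetals, erases the transient C2 stereocentre and gives 14.

Step 2. Conversion may stay low, and the electron-rich phenoxide may be degraded by over-oxidation through sulfate-radical side reactions. The fallback sets out from 3 and comes back at 5, and it reaches the same oxidation pattern through the quinone.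
- Teuber oxidation of 3 with Fremy's salt (aqueous phosphate buffer, acetone) attacks the free para position and gives 2-acetyl-3,5,6-trimethoxy-1,4-benzoquinone F4.
- This quinone is reduced at once with aqueous sodium dithionite to hydroquinone 5.

Step 7. The methoxymethyl cation released by the Lewis acid may alkylate the freed, electron-rich phenol rings. A further methyl ether next to boron-bound O6 may also be lost slowly. The fallback sets out from 14 and comes back at 16, and it separates acetal removal from ether cleavage.
- Brønsted-acid methanolysis (HCl, MeOH, 45 °C) removes both MOM groups, with the formaldehyde unit carried off as its dimethyl acetal, and 15 is isolated.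
- The 5-methyl ether alone is then cleaved through the C4=O/O5 aluminium chelate (AlCl3, MeCN, 60–70 °C, then warm dilute HCl), conditions suited to 6-hydroxy-5-methoxyflavones.

**Further compounds**
F1 | step 6 | 2-methoxy-6-(methoxymethoxy)benzaldehyde | COCOc1cccc(OC)c1C=O
F2 | step 6 | (E)-1-[2-hydroxy-3,4,6-trimethoxy-5-(methoxymethoxy)phenyl]-3-[2-methoxy-6-(methoxymethoxy)phenyl]prop-2-en-1-one | COCOc1cccc(OC)c1/C=C/C(=O)c1c(O)c(OC)c(OC)c(OCOC)c1OC
F3 | step 6 | racemic 5,7,8,6'-tetramethoxy-6,2'-bis(methoxymethoxy)flavanone | COCOc1cccc(OC)c1C1CC(=O)c2c(OC)c(OCOC)c(OC)c(OC)c2O1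
F4 | step 2 | 2-acetyl-3,5,6-trimethoxy-1,4-benzoquinone | CC(=O)C1=C(OC)C(=O)C(OC)=C(OC)C1=O
F0 | step 7 | none | none
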